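## Analysis of the target

The target 15 is a 20-membered macrocycle in which two benzene rings are joined twice: by a diaryl ether oxygen and by an unbranched chain of fourteen methylene groups (C1' on B6 through C14' on A3). Ring A is 1,3,5-trisubstituted, with a hydroxyl on A1, the chain on A3 and the ether oxygen on A5. Ring B is tetrasubstituted, with the ether oxygen on B1, hydroxyls on B2 and B4 and the chain on B6, so B1 lies between an oxygen-bearing carbon and the chain-bearing carbon. There is no stereocenter and no double bond outside the arenes. The sensitive part is ring B: with B1–O para to the B4 hydroxyl it is a hydroquinone-type mono-ether that oxidises easily once its phenols are free, so the phenols are best unmasked in the last step. The difficulty is the unsymmetrical diaryl ether, because B1 is electron-rich, flanked on both sides, and the B1–O bond must also close the large ring. The plan rests on one feature: without the ether bond each ring is a 5-alkylresorcinol, the aromatic form of a tetraketide whose C2 has added to its C7 ketone. C7 becomes the chain-bearing carbon (B6, A3), C3 and C5 carry the oxygens, and the carboxyl-bearing C2 becomes B1 in ring B and A2 in ring A. Cutting the ether and restoring the two carboxyl groups therefore uncovers a twofold-symmetric bis-resorcylate and, behind it, a linear C28 chain with six ketones.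

## Retrosynthetic reasoning

15 from 14. No skeletal bond is cut. The last step only removes two benzyl ethers (A1, B2) and an iodine on A2 by hydrogenolysis. This keeps the oxidisable phenols masked to the end, and the leftover iodine is the price paid for a symmetric precursor.

14 from 13. The bond cut is B1–O of the diaryl ether. It is the only cut that leaves two identical rings, whereas a cut in the chain would demand two differently built arenes. The forward reaction is a copper-catalysed intramolecular O-arylation. In 13 each ring carries iodine on the carbon between the chain and an oxygen, a benzyl ether on that neighbouring oxygen, and a free hydroxyl para to the iodine. The para relationship matters: after one C–O bond has formed, a second one would have to bridge para positions of both rings with single atoms, which is impossible. A free hydroxyl ortho to the iodine could instead close a dibenzodioxin. An oxidative phenol coupling of a decarboxylated, unprotected ring pair was not relied upon. Resorcinol-type phenoxyl radicals couple at carbon as readily as at oxygen, and the hydroquinone-type product is more easily oxidised than its precursor.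

13 from 12 from 11. The two C–I bonds are traced back to carboxyl groups. Decarboxylative ipso-iodination of 11 places the halogen exactly on the former C2 of each tetraketide, so the regiochemistry of B1 is settled by construction and not by directing effects. The para oxygen is kept as a methoxymethyl acetal during the iodination, since a free phenol would be iodinated on the ring, and is released afterwards.

11 from 10 from 9 from 8. The two hydroxyls of each ring in 8 are told apart by the ester. The ortho hydroxyl is hydrogen-bonded to it, so the para hydroxyl takes the temporary acetal first. The ortho hydroxyl then takes the benzyl group, and the ester is hydrolysed.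

8 from 7 (key disconnection). The bonds cut are B1–B6 and A2–A3, that is C2–C7 and C27–C22 of 7. This unfolds both arenes at once into one open chain, in which all carbons of the target, every oxygen and the correct oxidation level are already present. The forward reaction must make C2 add to C7 at each end and aromatise, in preference to other ring closures.

7 from 2 and 5. The bonds C6–C7 and C21–C22 are cut. Each ketone C7/C22 is an acyl carbon of a C16 diacid derivative, and C1–C6 is a triacetic ester unit used as its trianion 6. The forward reaction is a double terminal C-acylation.

2 from 1, and 5 from 3 via 4. The triacetic ester 2 comes from ring opening and deacetylation of the pyranone 1. The bis(N-methoxy-N-methylamide) 5 comes from the diacid 3 through its diimidazolide 4.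

## Alternatives that were turned down

Alternative 1: The chain bond C13'–C14' next to ring A is disconnected through a one-atom-larger cyclic sulfone A2. In the forward step, A2 is halogenated in situ at its benzylic α-carbon under strong base, undergoes 1,3-elimination to an episulfone and loses SO2 (Ramberg–Bäcklund), giving the alkene A1. Hydrogenation and cleavage of three methyl ethers would follow. In its favour, the macrocycle would be closed beforehand by S-alkylation, the most dependable way to make a large ring. The diaryl ether would be made intermolecularly between two different, fully protected arenes, with no question of which ring plays which role. On both points it is stronger than the chosen route. Against it, rings A and B must be bought or made as two separately functionalised arenes, one carrying a C13 ω-functionalised chain. They must still be joined by an O-arylation at the same crowded B1 carbon. The halogenation can also occur at the non-benzylic α'-carbon or on the electron-rich rings. Sulfur has to be introduced, oxidised and expelled, and three methyl ethers need a strong Lewis acid at the end. What the chosen strategy offers instead is the whole carbon skeleton with both arenes in four steps from two bulk chemicals, and protecting groups that leave by hydrogenolysis.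

Alternative 2: Ring B is disconnected at B1–B6 and B2–B3 into the aryloxymalonate A4 and the enone A5. In the forward step, Michael addition of A4 to A5 is followed by Claisen closure of the methyl ketone enolate onto one ester, giving the cyclohexane-1,3-dione A3. In its favour, the ether oxygen is attached to B1 by simple alkylation of a phenol before ring B exists, so no O-arylation at a hindered arene carbon is needed. On this point it is clearly stronger than the chosen route. Against it, the Michael donor is a hindered, fully substituted carbanion and its addition is reversible. A3 is at the wrong oxidation level: it must lose its ester from a carbon bearing an aryloxy group and then be dehydrogenated to the resorcinol. The oxidants or halogenating agents for that step also threaten the electron-rich ring A and the terminal alkene. The macrocycle must still be closed afterwards by an sp2–sp3 coupling between the aryl bromide and the hydroborated alkene. The chosen route gives both rings directly as arenes at the right oxidation level, from a symmetric precursor.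

Alternative 3: Ring A and the macrocycle are disconnected together, back to the diazo enone A7 that carries the aryl ethynyl ether of ring B. In the forward step, irradiation causes loss of N2 and a Wolff shift to a vinylketene. The ketene adds [2+2] to the tethered ynol ether, and the cyclobutenone opens and recloses by electrocyclisation to the phenol A6. In its favour, this is the most convergent plan: one step makes ring A with unambiguous substitution, sets the ether on A5 and closes the 20-membered ring. In step count it beats the chosen route. Against it, the ethynyl ether of a hindered, electron-rich phenol is laborious to make and hydrolyses easily. The α-diazo α'-methylene ketone can cyclise onto its own alkene. The short-lived ketene must find an alkyne sixteen atoms away at high dilution, whereas this benzannulation normally relies on an excess of alkyne. Three uncertain events are stacked in one step. The chosen route uses ionic, thermal reactions of known classes and puts its risk into a folding step whose two ends behave like well-studied monofunctional cases.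

Key step: step 4

Assumption: 7 is drawn as the all-keto tautomer although it should exist largely in enol forms, and Mg(OMe)2 and LiN(iPr)2 are taken as purchased solutions.

## Route

Step 1
Reactants: 1 dehydroacetic acid (3-acetyl-4-hydroxy-6-methyl-2H-pyran-2-one)
Product: 2 methyl 3,5-dioxohexanoate
Conditions: Mg(OMe)2, MeOH, reflux; then 1 M HCl
Reagents that add atoms: methanol (used as Mg(OMe)2 in MeOH), CO
Why: Methoxide opens the lactone of 1 and the resulting 2-acetyl tricarbonyl ester loses its acetyl group by retro-Claisen cleavage as methyl acetate, while magnesium chelation protects the 3,5-dioxo ester from further cleavage; this is the known alcoholysis–deacetylation of this pyranone.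

Step 2
Reactants: 3 hexadecanedioic acid
Product: 5 N1,N16-dimethoxy-N1,N16-dimethylhexadecanediamide, via hexadecanedioyl diimidazolide 4 (not isolated)
Conditions: CDI, CH2Cl2, rt; then MeNH(OMe)·HCl, rt
Reagents that add atoms: N,O-dimethylhydroxylamine hydrochloride, CNOC.Cl
Why: CDI converts both carboxyl groups into acyl imidazoles with loss of CO2, and acyl substitution by the amine gives the bis(N-methoxy-N-methylamide); the fourteen methylene groups of the target chain are already in place.

Step 3
Reactants: 2 methyl 3,5-dioxohexanoate; 5 N1,N16-dimethoxy-N1,N16-dimethylhexadecanediamide
Product: 7 dimethyl 3,5,7,22,24,26-hexaoxooctacosanedioate, via trilithium trianion of methyl 3,5-dioxohexanoate 6 (not isolated)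
Conditions: 2 (3 equiv), LiN(iPr)2 (9 equiv), THF, −78 to 0 °C; then 5 (1 equiv), −78 to 0 °C; cold 1 M HCl to pH 4; used crude
Reagents that add atoms: none
Why: Three equivalents of base per molecule of 2 remove the C2, C4 and C6 protons, and the terminal C6 carbanion of 6, the most basic and least hindered site, adds to each amide carbonyl; the chelated tetrahedral adduct survives until the quench and prevents over-addition. This is the terminal C-acylation of a β-tricarbonyl polyanion, run at both ends of 5.

Step 4
Reactants: 7 dimethyl 3,5,7,22,24,26-hexaoxooctacosanedioate
Product: 8 dimethyl 6,6'-(tetradecane-1,14-diyl)bis(2,4-dihydroxybenzoate)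
Conditions: KOH (6 equiv), MeOH, 0 °C to rt, 0.02 M; then 1 M HCl
Reagents that add atoms: none
Why: Of the carbons that can reach a ketone through a six-membered transition state, C2 (and C27), flanked by the ester and the C3 ketone, is doubly activated, whereas C8 is activated only once, so the C2 enolate is the ring-forming nucleophile. It adds to the C7 ketone (C27 to C22) in an intramolecular aldol reaction, each carbocycle closing in the 6-(enolendo)-exo-trig mode. E1cB loss of water and enolisation of the C3 and C5 carbonyls then give the benzene ring, and this irreversible aromatisation drains the reversible aldol equilibria. The closest known reaction type is the base-induced aldol cycloaromatisation of 3,5,7-trioxoalkanoates to 6-alkyl-2,4-dihydroxybenzoates, here run twice in one molecule. No stereocenter remains, because the carbinol centres of the aldol adducts are erased by dehydration. The step needs C2-to-C7 aldol closure in preference to Claisen closure of C6 onto the C1 ester, aldol closure of C8 onto C3, and lactonisation to a 4-hydroxy-2-pyranone. The acidity of C2 and the protic, mildly basic medium should secure this: the ester carbonyl is a poorer electrophile than the ketone there, the polyanion needed for Claisen closure is not formed, and lactonisation is an acid-side process. The two termini lie fourteen methylene groups apart and should fold independently, and dilution suppresses aldol reactions between molecules.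

Step 5
Reactants: 8 dimethyl 6,6'-(tetradecane-1,14-diyl)bis(2,4-dihydroxybenzoate)
Product: 9 dimethyl 6,6'-(tetradecane-1,14-diyl)bis[2-hydroxy-4-(methoxymethoxy)benzoate]
Conditions: MOMCl (2.2 equiv), iPr2NEt, CH2Cl2, 0 °C to rt
Reagents that add atoms: chloromethyl methyl ether, COCCl
Why: The 2-hydroxyl of each ring is held in a hydrogen bond to the ester carbonyl, so the more acidic and more accessible 4-hydroxyl is alkylated selectively (chemoselective O-alkylation of a 2,4-dihydroxybenzoate); the acetal withstands the basic steps that follow.

Step 6
Reactants: 9 dimethyl 6,6'-(tetradecane-1,14-diyl)bis[2-hydroxy-4-(methoxymethoxy)benzoate]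
Product: 10 dimethyl 6,6'-(tetradecane-1,14-diyl)bis[2-(benzyloxy)-4-(methoxymethoxy)benzoate]
Conditions: BnBr, K2CO3, DMF, 60 °C
Reagents that add atoms: benzyl bromide, BrCc1ccccc1
Why: Williamson etherification under forcing conditions alkylates the remaining hydrogen-bonded hydroxyl; benzyl is chosen because the final hydrogenolysis removes it together with the residual iodine.

Step 7
Reactants: 10 dimethyl 6,6'-(tetradecane-1,14-diyl)bis[2-(benzyloxy)-4-(methoxymethoxy)benzoate]
Product: 11 6,6'-(tetradecane-1,14-diyl)bis[2-(benzyloxy)-4-(methoxymethoxy)benzoic acid]
Conditions: KOH, DMSO/H2O, 90 °C; then cold 1 M HCl to pH 4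
Reagents that add atoms: potassium hydroxide, [K+].[OH-]
Why: Saponification of a 2,6-disubstituted benzoate is slow and needs hot hydroxide in aqueous DMSO, which benzyl ethers and the acetals tolerate; cautious acidification frees the acid without cleaving the acetal or protonating the electron-rich ring at the ipso carbon.

Step 8
Reactants: 11 6,6'-(tetradecane-1,14-diyl)bis[2-(benzyloxy)-4-(methoxymethoxy)benzoic acid]
Product: 12 1,14-bis[3-(benzyloxy)-2-iodo-5-(methoxymethoxy)phenyl]tetradecane
Conditions: I2, K3PO4, MeCN, 100 °C, sealed tube, dark
Reagents that add atoms: iodine, II
Why: Transition-metal-free decarboxylative iodination of an electron-rich ortho-alkoxybenzoic acid: the carboxylate, twisted out of the ring plane by its two ortho substituents, takes up iodine and passes it to the ipso carbon as CO2 leaves, so the halogen lands on the former carboxyl carbon and not on the two open ring positions. The basic medium keeps the acetals intact.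

Step 9
Reactants: 12 1,14-bis[3-(benzyloxy)-2-iodo-5-(methoxymethoxy)phenyl]tetradecane
Product: 13 5,5'-(tetradecane-1,14-diyl)bis[3-(benzyloxy)-4-iodophenol]
Conditions: HCl (cat.), MeOH/THF, 40 °C
Reagents that add atoms: none
Why: Acid-catalysed transacetalisation to methanol cleaves the aryl methoxymethyl ethers; benzyl ethers and aryl iodides should survive these mild conditions, which are kept dilute in acid to avoid protodeiodination.

Step 10
Reactants: 13 5,5'-(tetradecane-1,14-diyl)bis[3-(benzyloxy)-4-iodophenol]
Product: 14 A1,B2-di-O-benzyl-A2-iodorobustol (20-membered diaryl ether; ring A with benzyloxy on A1 and iodine on A2, ring B with benzyloxy on B2 and free hydroxyl on B4)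
Conditions: CuI (0.5 equiv), picolinic acid, K3PO4 (2 equiv), DMSO, 90 °C, slow addition to 2 mM, Ar
Reagents that add atoms: none
Why: Ullmann-type intramolecular O-arylation: the copper phenoxide formed from one ring and monovalent copper couples with the C–I bond of the other ring, forming A5–O–B1 and the 20-membered ring, and slow addition keeps cyclisation ahead of oligomerisation. Because the hydroxyl of each ring is para to its own iodine, no ring can close on itself and a second ether bridge between the rings is geometrically impossible. The ring that acts as electrophile therefore becomes ring B, and the other keeps its iodine on A2.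

Step 11
Reactants: 14 A1,B2-di-O-benzyl-A2-iodorobustol
Product: 15 robustol (target)
Conditions: H2 (1 atm), 10% Pd/C (palladium on carbon), Et3N, EtOAc/MeOH, rt
Reagents that add atoms: none
Why: Hydrogenolysis cleaves both benzyl ethers and, with Et3N as acid scavenger, reduces the aryl C–I bond (hydrodehalogenation) in the same operation; the diaryl ether and the arenes are stable under these conditions, and the air-sensitive phenols appear only here.

## Compound list

1 | dehydroacetic acid (3-acetyl-4-hydroxy-6-methyl-2H-pyran-2-one) | CC(=O)C1=C(O)C=C(C)OC1=O | starting material
2 | methyl 3,5-dioxohexanoate | COC(=O)CC(=O)CC(C)=O | intermediate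
3 | hexadecanedioic acid | OC(=O)CCCCCCCCCCCCCCC(=O)O | starting material
4 | hexadecanedioyl diimidazolide (1,16-di(imidazol-1-yl)hexadecane-1,16-dione), not isolated | O=C(CCCCCCCCCCCCCCC(=O)n1ccnc1)n1ccnc1 | intermediate
5 | N1,N16-dimethoxy-N1,N16-dimethylhexadecanediamide | CON(C)C(=O)CCCCCCCCCCCCCCC(=O)N(C)OC | intermediate
6 | trilithium trianion of methyl 3,5-dioxohexanoate (tris-enolate), not isolated | [Li+].[Li+].[Li+].C=C([O-])C=C([O-])C=C([O-])OC | intermediate
7 | dimethyl 3,5,7,22,24,26-hexaoxooctacosanedioate (all-keto tautomer drawn) | COC(=O)CC(=O)CC(=O)CC(=O)CCCCCCCCCCCCCCC(=O)CC(=O)CC(=O)CC(=O)OC | intermediate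
8 | dimethyl 6,6'-(tetradecane-1,14-diyl)bis(2,4-dihydroxybenzoate) | COC(=O)c1c(O)cc(O)cc1CCCCCCCCCCCCCCc1cc(O)cc(O)c1C(=O)OC | intermediate
9 | dimethyl 6,6'-(tetradecane-1,14-diyl)bis[2-hydroxy-4-(methoxymethoxy)benzoate] | COCOc1cc(O)c(C(=O)OC)c(CCCCCCCCCCCCCCc2cc(OCOC)cc(O)c2C(=O)OC)c1 | intermediate
10 | dimethyl 6,6'-(tetradecane-1,14-diyl)bis[2-(benzyloxy)-4-(methoxymethoxy)benzoate] | COCOc1cc(OCc2ccccc2)c(C(=O)OC)c(CCCCCCCCCCCCCCc2cc(OCOC)cc(OCc3ccccc3)c2C(=O)OC)c1 | intermediate
11 | 6,6'-(tetradecane-1,14-diyl)bis[2-(benzyloxy)-4-(methoxymethoxy)benzoic acid] | COCOc1cc(OCc2ccccc2)c(C(=O)O)c(CCCCCCCCCCCCCCc2cc(OCOC)cc(OCc3ccccc3)c2C(=O)O)c1 | intermediate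
12 | 1,14-bis[3-(benzyloxy)-2-iodo-5-(methoxymethoxy)phenyl]tetradecane | COCOc1cc(OCc2ccccc2)c(I)c(CCCCCCCCCCCCCCc2cc(OCOC)cc(OCc3ccccc3)c2I)c1 | intermediate
13 | 5,5'-(tetradecane-1,14-diyl)bis[3-(benzyloxy)-4-iodophenol] | Oc1cc(OCc2ccccc2)c(I)c(CCCCCCCCCCCCCCc2cc(O)cc(OCc3ccccc3)c2I)c1 | intermediate
14 | A1,B2-di-O-benzyl-A2-iodorobustol | Ic1c(OCc2ccccc2)cc(Oc2c(OCc3ccccc3)cc(O)cc2CCCCCCCCCCCCCC4)cc14 | intermediate
15 | robustol (CNP0173380.0) | Oc1cc2cc(c1)Oc1c(O)cc(O)cc1CCCCCCCCCCCCCC2 | target

## Step count and least certain steps

Total: 11 steps. Longest linear sequence: 10 steps (step 1, then steps 3 to 11); step 2 is a one-step branch.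

Step 4 (key step). The most likely failure is misdirected ring closure at one or both termini: carbanion attack of C6 on the ester (Claisen condensation) or O-acylation to a pyranone. With two reactive ends in one molecule, aldol cross-linking between molecules is also possible. The fallback removes the electrophilic ester from the folding substrate. It sets out from 5. Double C-acylation of the lithium dianion of 2,2-dimethyl-6-(2-oxopropyl)-4H-1,3-dioxin-4-one F1 should give the bis(diketo-dioxinone) F2. F1 is made from 2,2,6-trimethyl-4H-1,3-dioxin-4-one by enolisation with LiN(SiMe3)2 and acetylation with acetyl chloride. In F2 the C1 carbonyl is locked in the dioxinone ring and is no target for C6. Et3N in CH2Cl2 should then bring about the same C2-to-C7 aldol aromatisation to 5,5'-(tetradecane-1,14-diyl)bis(7-hydroxy-2,2-dimethyl-4H-1,3-benzodioxin-4-one) F3. NaOMe in MeOH opens both acetonides to the methyl esters and the route is rejoined at 8.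

Step 10. The most likely failure is slow coupling at the C–I bond, which is flanked on both sides, electron-rich and further deactivated when its own para hydroxyl is deprotonated. Oligomerisation and protodeiodination would then take over. The fallback breaks the symmetry so that the electrophilic ring is not a phenoxide. It sets out from 12. Acidic methanolysis stopped at partial conversion should give the mono-phenol 3-(benzyloxy)-5-{14-[3-(benzyloxy)-2-iodo-5-(methoxymethoxy)phenyl]tetradecyl}-4-iodophenol F4. Recovered 12 is recycled, and over-cleaved 13 is re-acetalised to 12. The same copper-catalysed closure then pairs one phenoxide with a neutral iodoarene and should give A1,B2-di-O-benzyl-A2-iodo-B4-O-(methoxymethyl)robustol F5. Acidic methanolysis of F5 rejoins the route at 14.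

Step 8. The most likely failures are protodecarboxylation or ring iodination at the two open positions in place of ipso substitution, and acetal loss if acid builds up. The fallback replaces the carboxyl by nitrogen first. It sets out from 11. Curtius rearrangement with diphenylphosphoryl azide and Et3N in toluene at 80 °C should give the bis-isocyanate 1,14-bis[3-(benzyloxy)-2-isocyanato-5-(methoxymethoxy)phenyl]tetradecane F6. Aqueous KOH in THF hydrolyses it to 6,6'-(tetradecane-1,14-diyl)bis[2-(benzyloxy)-4-(methoxymethoxy)aniline] F7. Aprotic diazotisation–iodination (tert-butyl nitrite, CH2I2, MeCN, 60 °C, a Sandmeyer-type reaction) rejoins the route at 12.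

Step 3. The most likely failures are incomplete acylation at one of the two amide ends, caused by aggregation of the trianion, and premature cyclisation of the product during the acidic quench. The fallback avoids polyanions. It sets out from 2 and 3. Silylation of 2 (Me3SiCl and Et3N, then LiN(iPr)2 and Me3SiCl) gives 1-methoxy-1,3,5-tris(trimethylsilyloxy)hexa-1,3,5-triene F8. Oxalyl chloride with catalytic DMF converts 3 into hexadecanedioyl dichloride F9. Lewis-acid-mediated terminal acylation of F8 by F9 (TiCl4, CH2Cl2, −78 °C, a Mukaiyama-type Claisen condensation) and mild hydrolytic work-up rejoin the route at 7.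

## Further compounds

F1 | step 4 | 2,2-dimethyl-6-(2-oxopropyl)-4H-1,3-dioxin-4-one | CC(=O)CC1=CC(=O)OC(C)(C)O1
F2 | step 4 | 6,6'-(2,4,19,21-tetraoxodocosane-1,22-diyl)bis(2,2-dimethyl-4H-1,3-dioxin-4-one) | CC1(C)OC(=O)C=C(CC(=O)CC(=O)CCCCCCCCCCCCCCC(=O)CC(=O)CC2=CC(=O)OC(C)(C)O2)O1
F3 | step 4 | 5,5'-(tetradecane-1,14-diyl)bis(7-hydroxy-2,2-dimethyl-4H-1,3-benzodioxin-4-one) | CC1(C)OC(=O)c2c(CCCCCCCCCCCCCCc3cc(O)cc4OC(C)(C)OC(=O)c34)cc(O)cc2O1
F4 | step 10 | 3-(benzyloxy)-5-{14-[3-(benzyloxy)-2-iodo-5-(methoxymethoxy)phenyl]tetradecyl}-4-iodophenol | COCOc1cc(OCc2ccccc2)c(I)c(CCCCCCCCCCCCCCc2cc(O)cc(OCc3ccccc3)c2I)c1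
F5 | step 10 | A1,B2-di-O-benzyl-A2-iodo-B4-O-(methoxymethyl)robustol | Ic1c(OCc2ccccc2)cc(Oc2c(OCc3ccccc3)cc(OCOC)cc2CCCCCCCCCCCCCC4)cc14
F6 | step 8 | 1,14-bis[3-(benzyloxy)-2-isocyanato-5-(methoxymethoxy)phenyl]tetradecane | COCOc1cc(OCc2ccccc2)c(N=C=O)c(CCCCCCCCCCCCCCc2cc(OCOC)cc(OCc3ccccc3)c2N=C=O)c1
F7 | step 8 | 6,6'-(tetradecane-1,14-diyl)bis[2-(benzyloxy)-4-(methoxymethoxy)aniline] | COCOc1cc(OCc2ccccc2)c(N)c(CCCCCCCCCCCCCCc2cc(OCOC)cc(OCc3ccccc3)c2N)c1
F8 | step 3 | 1-methoxy-1,3,5-tris(trimethylsilyloxy)hexa-1,3,5-triene (double-bond geometry not defined) | COC(O[Si](C)(C)C)=CC(O[Si](C)(C)C)=CC(=C)O[Si](C)(C)C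
F9 | step 3 | hexadecanedioyl dichloride | ClC(=O)CCCCCCCCCCCCCCC(=O)Cl
A1 | alternative 1 | tri-O-methyl-1',2'-didehydrorobustol, (E) isomer drawn | COc1cc(/C=C/CCCCCCCCCCCCc2cc(OC)cc(OC)c2O3)cc3c1
A2 | alternative 1 | 21-membered cyclic sulfone, ring A–CH2–SO2–(CH2)13–ring B, with the diaryl ether and three O-methyl groups in place | COc1cc(CS(=O)(=O)CCCCCCCCCCCCCc2cc(OC)cc(OC)c2O3)cc3c1
A3 | alternative 2 | methyl 1-(3-bromo-5-methoxyphenoxy)-2,4-dioxo-6-(tetradec-13-enyl)cyclohexane-1-carboxylate, racemic mixture of diastereomers | COC(=O)C1(Oc2cc(Br)cc(OC)c2)C(=O)CC(=O)CC1CCCCCCCCCCCCC=C
A4 | alternative 2 | dimethyl 2-(3-bromo-5-methoxyphenoxy)propanedioate | COC(=O)C(Oc1cc(Br)cc(OC)c1)C(=O)OC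
A5 | alternative 2 | (E)-octadeca-3,17-dien-2-one | CC(=O)/C=C/CCCCCCCCCCCCC=C
A6 | alternative 3 | robustol B2,B4-dimethyl ether | Oc1cc2cc(c1)Oc1c(OC)cc(OC)cc1CCCCCCCCCCCCCC2
A7 | alternative 3 | 1-diazo-17-[2-(ethynyloxy)-3,5-dimethoxyphenyl]-3-methylideneheptadecan-2-one | [N-]=[N+]=CC(=O)C(=C)CCCCCCCCCCCCCCc1cc(OC)cc(OC)c1OC#C
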